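**Plan**
- Retrosynthesis: the four MOM ethers are put back first. Ring C is then cut at C2–C3 and C4–C4a together, giving an α-diazoketone whose acyl carbon is the later C4 and whose diazo carbon is the later C3. Next come the O1–C2 ether bond, then the three aryl–prenyl bonds and the aryl–C2 bond.
- Enabling feature: C2 is a benzylic carbon bearing O1, so it can be the migrating α-carbon of an α-aryloxy acid derivative. C4a is the only unsubstituted carbon of the phloroglucinol ring A, ortho to O1 and O5 and para to O7, and sits six atoms from the ketene carbon that the shift produces.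
- Forward: the ring A phenol and the ring B hydroxy ester are each built by directed ortho-lithiations and joined through O1–C2. Ring C is closed last by a photochemical Wolff shift with acylation in the same flask, and deprotection ends the route.
- Stereochemistry: C2 is set as the (S)-alcohol by asymmetric transfer hydrogenation of an aryl glyoxylate, inverted once in the Mitsunobu etherification to the (R)-ether, and carried with retention through the Wolff shift. The descriptor becomes (2S) in the flavanone only because the CIP ranking of the neighbours changes.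

Key step: step 13

Assumption: the target is read as the (2S)-flavanone, and aryl MOM ethers and prenyl groups are taken to tolerate 365 nm light and millimolar CF3CO2H at or below 0 °C.

Abbreviations: MOM = methoxymethyl; MOM-oxy = methoxymethoxy; prenyl = 3-methylbut-2-enyl; TIPS = triisopropylsilyl.

**Route**

Step 1
Reactants: 1 phloroglucinol (benzene-1,3,5-triol)
Product: 2 5-(triisopropylsilyloxy)benzene-1,3-diol
Conditions: 1 (3 equiv), TIPSCl (1 equiv), imidazole, DMF, 0 °C → rt
Reagents that add atoms: chlorotriisopropylsilane, CC(C)[Si](Cl)(C(C)C)C(C)C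
Why: Statistical silyl ether formation on the symmetric triol, with the triol in excess, should give mainly the mono-silyl ether and marks the oxygen that later becomes O1.

Step 2
Reactants: 2 5-(triisopropylsilyloxy)benzene-1,3-diol
Product: 3 [3,5-bis(MOM-oxy)phenoxy]triisopropylsilane
Conditions: MOMCl (2.5 equiv), i-Pr2NEt, CH2Cl2, 0 °C → rt
Reagents that add atoms: chloromethyl methyl ether, COCCl
Why: O-alkylation of both remaining phenols with the chloromethyl ether under amine base (acetal-type ether formation) gives the two MOM-oxy groups that later direct the ortho-lithiations.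

Step 3
Reactants: 3 [3,5-bis(MOM-oxy)phenoxy]triisopropylsilane; 4 prenyl bromide (1-bromo-3-methylbut-2-ene)
Product: 6 [3,5-bis(MOM-oxy)-4-prenylphenoxy]triisopropylsilane, via aryllithium 5 (not isolated)
Conditions: n-BuLi (1.1 equiv), THF, 0 °C; then CuBr·SMe2 (10 mol%), 4, −78 °C → rt
Reagents that add atoms: none
Why: Directed ortho-metalation should occur at the carbon between the two MOM-oxy groups, away from the bulky non-directing silyl ether, and copper-catalysed SN2 alkylation of the aryllithium installs the future C6 prenyl group.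

Step 4
Reactants: 6 [3,5-bis(MOM-oxy)-4-prenylphenoxy]triisopropylsilane; 4 prenyl bromide
Product: 8 [3,5-bis(MOM-oxy)-2,4-diprenylphenoxy]triisopropylsilane, via aryllithium 7 (not isolated)
Conditions: s-BuLi (1.2 equiv), TMEDA, THF, −78 → −40 °C; then CuBr·SMe2 (10 mol%), 4, −78 → 0 °C
Reagents that add atoms: none
Why: The two remaining ring hydrogens are equivalent and each is ortho to a MOM-oxy group, so a second directed ortho-metalation (kept cold to hold back silyl migration from oxygen to carbon) and copper-catalysed prenylation can only give the 2,4-diprenyl pattern (future C6 and C8).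

Step 5
Reactants: 8 [3,5-bis(MOM-oxy)-2,4-diprenylphenoxy]triisopropylsilane
Product: 9 3,5-bis(MOM-oxy)-2,4-diprenylphenol
Conditions: Bu4NF (1.1 equiv), AcOH (1.1 equiv), THF, 0 °C
Reagents that add atoms: none
Why: Fluoride-driven cleavage of the aryl silyl ether leaves MOM ethers and alkenes untouched and frees the phenol whose oxygen becomes O1.

Step 6
Reactants: 10 resorcinol (benzene-1,3-diol)
Product: 11 1,3-bis(MOM-oxy)benzene
Conditions: MOMCl (2.4 equiv), i-Pr2NEt, CH2Cl2, 0 °C → rt
Reagents that add atoms: chloromethyl methyl ether, COCCl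
Why: Double O-alkylation with the chloromethyl ether gives the substrate for cooperative ortho-direction.

Step 7
Reactants: 11 1,3-bis(MOM-oxy)benzene; 4 prenyl bromide
Product: 13 1,3-bis(MOM-oxy)-2-prenylbenzene, via aryllithium 12 (not isolated)
Conditions: n-BuLi (1.1 equiv), THF, 0 °C → rt; then CuBr·SMe2 (10 mol%), 4, −78 °C → rt
Reagents that add atoms: none
Why: Directed ortho-metalation at the carbon between the two MOM-oxy groups, followed by copper-catalysed SN2 prenylation, places the future C3' prenyl group.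

Step 8
Reactants: 13 1,3-bis(MOM-oxy)-2-prenylbenzene; 14 diethyl oxalate
Product: 16 ethyl 2-[2,4-bis(MOM-oxy)-3-prenylphenyl]-2-oxoacetate, via aryllithium 15 (not isolated)
Conditions: n-BuLi (1.2 equiv), TMEDA, THF, −20 → 0 °C; then added to 14 (3 equiv), THF, −78 °C; aq. NH4Cl
Reagents that add atoms: none
Why: A second directed ortho-metalation next to one MOM-oxy group and inverse addition to excess oxalate diester (acylation of an organolithium) should stop at the α-keto ester, because the tetrahedral adduct persists until the quench.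

Step 9
Reactants: 16 ethyl 2-[2,4-bis(MOM-oxy)-3-prenylphenyl]-2-oxoacetate
Product: 17 ethyl (2S)-2-[2,4-bis(MOM-oxy)-3-prenylphenyl]-2-hydroxyacetate
Conditions: RuCl(TsDPEN)(p-cymene) (1 mol%, enantiomer chosen for the (S)-alcohol), HCO2H/Et3N (5:2), DMF, 25 °C
Reagents that add atoms: none
Why: Noyori-type asymmetric transfer hydrogenation of an aryl α-keto ester, with the aryl group held over the η6-arene of the chosen catalyst enantiomer, should deliver hydride to the face that gives the (S)-alcohol and so set the only stereocentre of the route without reducing the alkenes; the sense is to be checked by Mosher ester analysis.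

Step 10
Reactants: 9 3,5-bis(MOM-oxy)-2,4-diprenylphenol; 17 ethyl (2S)-2-[2,4-bis(MOM-oxy)-3-prenylphenyl]-2-hydroxyacetate
Product: 18 ethyl (2R)-2-[2,4-bis(MOM-oxy)-3-prenylphenyl]-2-[3,5-bis(MOM-oxy)-2,4-diprenylphenoxy]acetate
Conditions: PPh3, DIAD, toluene, 0 °C → rt
Reagents that add atoms: none
Why: Mitsunobu etherification proceeds by SN2 displacement of the oxyphosphonium at a carbon that has no β-hydrogen and is deactivated towards ionisation by the ester, so O1–C2 should form with inversion and the (S)-alcohol gives the (R)-aryl ether.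

Step 11
Reactants: 18 ethyl (2R)-2-[2,4-bis(MOM-oxy)-3-prenylphenyl]-2-[3,5-bis(MOM-oxy)-2,4-diprenylphenoxy]acetate
Product: 19 (2R)-2-[2,4-bis(MOM-oxy)-3-prenylphenyl]-2-[3,5-bis(MOM-oxy)-2,4-diprenylphenoxy]acetic acid
Conditions: LiOH·H2O (2 equiv), THF/H2O (3:1), 0 °C → rt; then 0.5 M HCl to pH 4, 0 °C
Reagents that add atoms: lithium hydroxide, [Li+].[OH-]
Why: Saponification by acyl–oxygen cleavage in aqueous medium should outrun enolisation of the α-aryloxy ester, so the acid keeps its configuration, and the MOM ethers survive the brief cold acidification.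

Step 12
Reactants: 19 (2R)-2-[2,4-bis(MOM-oxy)-3-prenylphenyl]-2-[3,5-bis(MOM-oxy)-2,4-diprenylphenoxy]acetic acid
Product: 21 (3R)-3-[2,4-bis(MOM-oxy)-3-prenylphenyl]-3-[3,5-bis(MOM-oxy)-2,4-diprenylphenoxy]-1-diazopropan-2-one, via mixed carbonic anhydride 20 (not isolated)
Conditions: i-BuOCOCl, N-methylmorpholine, THF, −20 °C; then CH2N2 (Et2O, 3 equiv), −20 → 0 °C
Reagents that add atoms: diazomethane, C=[N+]=[N-]
Why: Activation as the mixed isobutyl carbonic anhydride with a weak tertiary amine at low temperature avoids ketene formation and racemisation, and acylation of diazomethane at the acyl carbon gives the α-diazoketone (first stage of an Arndt–Eistert sequence).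

Step 13
Reactants: 21 (3R)-3-[2,4-bis(MOM-oxy)-3-prenylphenyl]-3-[3,5-bis(MOM-oxy)-2,4-diprenylphenoxy]-1-diazopropan-2-one
Product: 24 (2S)-2-[2,4-bis(MOM-oxy)-3-prenylphenyl]-5,7-bis(MOM-oxy)-6,8-diprenylchroman-4-one, via ketene 22 (not isolated), via acyl trifluoroacetate 23 (not isolated)
Conditions: hν (365 nm LED), dry degassed CH2Cl2 (0.005 M), −30 °C; then CF3CO2H (2 equiv), −30 → 0 °C; aq. NaHCO3
Reagents that add atoms: none
Why: Proposed new method: Irradiation of the s-Z α-diazoketone expels N2 while C2 migrates from the acyl carbon to the former diazo carbon (Wolff rearrangement, making C2–C3 with retention at the migrating centre) to give ketene 22, whose C4 is the only strong electrophile in the non-nucleophilic medium. CF3CO2H, added only after the diazo compound is consumed, adds across the ketene to give acyl trifluoroacetate 23, which acylates C4a of ring A (making C4–C4a) and returns the acid. The closest known reaction types are the Arndt–Eistert homologation of α-alkoxy acids, which fixes the stereochemical course of the shift, and the trifluoroacetic-anhydride-mediated Friedel–Crafts closure of 3-aryloxypropanoic acids to chroman-4-ones; the new element is ending a Wolff rearrangement by C-acylation of a tethered arene. Ring C closes by 6-exo-trig attack of the arene carbon on the acyl carbon, followed by rearomatisation. No new stereocentre is made: C2 is carried over from the (R)-acid with retention and is named (S) only because the CIP ranking of its neighbours changes. The step needs C-acylation at C4a over capture of the ketene or anhydride by the prenyl alkenes or MOM oxygens; C4a is the only unsubstituted carbon of ring A, is activated by O1, O5 and O7, and reaches C4 through a six-membered transition state, while high dilution suppresses ketene dimerisation.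

Step 14
Reactants: 24 (2S)-2-[2,4-bis(MOM-oxy)-3-prenylphenyl]-5,7-bis(MOM-oxy)-6,8-diprenylchroman-4-one
Product: 25 (2S)-2-(2,4-dihydroxy-3-prenylphenyl)-5,7-dihydroxy-6,8-diprenylchroman-4-one (target)
Conditions: HCl (1.5 M in MeOH), 25–40 °C, under argon
Reagents that add atoms: none
Why: Acid-catalysed transacetalisation to methanol should remove the four aryl MOM ethers under conditions where flavanones do not open to chalcones (a base-mediated path), so C2 stays (S), with acid strength and temperature kept low to avoid cyclisation of prenyl groups onto neighbouring phenols.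

**Compound list**
1 | phloroglucinol | Oc1cc(O)cc(O)c1 | starting material
2 | 5-(triisopropylsilyloxy)benzene-1,3-diol | CC(C)[Si](Oc1cc(O)cc(O)c1)(C(C)C)C(C)C | intermediate
3 | [3,5-bis(MOM-oxy)phenoxy]triisopropylsilane | COCOc1cc(OCOC)cc(O[Si](C(C)C)(C(C)C)C(C)C)c1 | intermediate
4 | prenyl bromide (1-bromo-3-methylbut-2-ene) | CC(C)=CCBr | starting material
5 | [2,6-bis(MOM-oxy)-4-(triisopropylsilyloxy)phenyl]lithium | [Li]c1c(OCOC)cc(O[Si](C(C)C)(C(C)C)C(C)C)cc1OCOC | intermediate
6 | [3,5-bis(MOM-oxy)-4-prenylphenoxy]triisopropylsilane | COCOc1cc(O[Si](C(C)C)(C(C)C)C(C)C)cc(OCOC)c1CC=C(C)C | intermediate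
7 | [2,4-bis(MOM-oxy)-3-prenyl-6-(triisopropylsilyloxy)phenyl]lithium | [Li]c1c(OCOC)c(CC=C(C)C)c(OCOC)cc1O[Si](C(C)C)(C(C)C)C(C)C | intermediate
8 | [3,5-bis(MOM-oxy)-2,4-diprenylphenoxy]triisopropylsilane | COCOc1cc(O[Si](C(C)C)(C(C)C)C(C)C)c(CC=C(C)C)c(OCOC)c1CC=C(C)C | intermediate
9 | 3,5-bis(MOM-oxy)-2,4-diprenylphenol | COCOc1cc(O)c(CC=C(C)C)c(OCOC)c1CC=C(C)C | intermediate
10 | resorcinol | Oc1cccc(O)c1 | starting material
11 | 1,3-bis(MOM-oxy)benzene | COCOc1cccc(OCOC)c1 | intermediate
12 | [2,6-bis(MOM-oxy)phenyl]lithium | [Li]c1c(OCOC)cccc1OCOC | intermediate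
13 | 1,3-bis(MOM-oxy)-2-prenylbenzene | COCOc1cccc(OCOC)c1CC=C(C)C | intermediate
14 | diethyl oxalate | CCOC(=O)C(=O)OCC | starting material
15 | [2,4-bis(MOM-oxy)-3-prenylphenyl]lithium | [Li]c1ccc(OCOC)c(CC=C(C)C)c1OCOC | intermediate
16 | ethyl 2-[2,4-bis(MOM-oxy)-3-prenylphenyl]-2-oxoacetate | CCOC(=O)C(=O)c1ccc(OCOC)c(CC=C(C)C)c1OCOC | intermediate
17 | ethyl (2S)-2-[2,4-bis(MOM-oxy)-3-prenylphenyl]-2-hydroxyacetate | O[C@H](C(=O)OCC)c1ccc(OCOC)c(CC=C(C)C)c1OCOC | intermediate
18 | ethyl (2R)-2-[2,4-bis(MOM-oxy)-3-prenylphenyl]-2-[3,5-bis(MOM-oxy)-2,4-diprenylphenoxy]acetate | COCOc1cc(O[C@@H](C(=O)OCC)c2ccc(OCOC)c(CC=C(C)C)c2OCOC)c(CC=C(C)C)c(OCOC)c1CC=C(C)C | intermediate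
19 | (2R)-2-[2,4-bis(MOM-oxy)-3-prenylphenyl]-2-[3,5-bis(MOM-oxy)-2,4-diprenylphenoxy]acetic acid | COCOc1cc(O[C@@H](C(=O)O)c2ccc(OCOC)c(CC=C(C)C)c2OCOC)c(CC=C(C)C)c(OCOC)c1CC=C(C)C | intermediate
20 | mixed anhydride of 19 with isobutyl hydrogen carbonate, (2R) | COCOc1cc(O[C@@H](C(=O)OC(=O)OCC(C)C)c2ccc(OCOC)c(CC=C(C)C)c2OCOC)c(CC=C(C)C)c(OCOC)c1CC=C(C)C | intermediate
21 | (3R)-3-[2,4-bis(MOM-oxy)-3-prenylphenyl]-3-[3,5-bis(MOM-oxy)-2,4-diprenylphenoxy]-1-diazopropan-2-one | COCOc1cc(O[C@@H](C(=O)C=[N+]=[N-])c2ccc(OCOC)c(CC=C(C)C)c2OCOC)c(CC=C(C)C)c(OCOC)c1CC=C(C)C | intermediate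
22 | (3S)-3-[2,4-bis(MOM-oxy)-3-prenylphenyl]-3-[3,5-bis(MOM-oxy)-2,4-diprenylphenoxy]prop-1-en-1-one (ketene) | COCOc1cc(O[C@@H](C=C=O)c2ccc(OCOC)c(CC=C(C)C)c2OCOC)c(CC=C(C)C)c(OCOC)c1CC=C(C)C | intermediate
23 | (3S)-3-[2,4-bis(MOM-oxy)-3-prenylphenyl]-3-[3,5-bis(MOM-oxy)-2,4-diprenylphenoxy]propanoic trifluoroacetic anhydride | COCOc1cc(O[C@@H](CC(=O)OC(=O)C(F)(F)F)c2ccc(OCOC)c(CC=C(C)C)c2OCOC)c(CC=C(C)C)c(OCOC)c1CC=C(C)C | intermediate
24 | (2S)-2-[2,4-bis(MOM-oxy)-3-prenylphenyl]-5,7-bis(MOM-oxy)-6,8-diprenylchroman-4-one | CC(C)=CCc1c(OCOC)ccc([C@@H]2CC(=O)c3c(OCOC)c(CC=C(C)C)c(OCOC)c(CC=C(C)C)c3O2)c1OCOC | intermediate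
25 | (2S)-2-(2,4-dihydroxy-3-prenylphenyl)-5,7-dihydroxy-6,8-diprenylchroman-4-one | CC(C)=CCc1c(O)ccc([C@@H]2CC(=O)c3c(O)c(CC=C(C)C)c(O)c(CC=C(C)C)c3O2)c1O | target

**Count and risks**
Total step count: 14. Longest linear sequence: 10 steps (steps 1–5 and 10–14, from phloroglucinol).

Steps most likely to fail:

1. Step 13. The ketene may be lost to dimerisation or photochemical decarbonylation before the acid is added, or its capture and ring closure may be slow enough for acid-mediated loss of a MOM group to compete. The fallback separates the two events with known chemistry and sets out from 21. Irradiation (365 nm) in THF/H2O (9:1) traps the ketene with water as it forms and should give, by classical Arndt–Eistert homologation with retention, (3S)-3-[2,4-bis(MOM-oxy)-3-prenylphenyl]-3-[3,5-bis(MOM-oxy)-2,4-diprenylphenoxy]propanoic acid F1. This acid should close under (CF3CO)2O in CH2Cl2 at 0 °C by intramolecular Friedel–Crafts acylation at C4a, coming back to the route at 24.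

2. Step 10. The hindered, weakly acidic phenol may react slowly with the hindered oxyphosphonium, and partial ionisation at the benzylic carbon next to the electron-rich ring B may erode the enantiomeric purity. The fallback forms O1–C2 by carbene O–H insertion instead of substitution and sets out from 16. Condensation with TsNHNH2 (MeOH, 25 °C) should give ethyl 2-[2,4-bis(MOM-oxy)-3-prenylphenyl]-2-(tosylhydrazinylidene)acetate F2. Treatment with DBU in CH2Cl2 should eliminate sulfinate (Bamford–Stevens type) to give ethyl 2-[2,4-bis(MOM-oxy)-3-prenylphenyl]-2-diazoacetate F3. Enantioselective O–H insertion of F3 into phenol 9 (Pd(PhCN)2Cl2 (5 mol%), chiral spiro-bis(oxazoline) ligand of the antipode that delivers the (R)-ether, NaB[3,5-(CF3)2C6H3]4, CHCl3, 25 °C) comes back to the route at 18.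

3. Step 14. Prenyl groups may cyclise onto the freed ortho-phenols under acid, and prolonged acid exposure may partly scramble C2 through reversible opening of ring C. The fallback avoids protic acid and sets out from 24. Exchange of the four MOM groups for silyl groups (Et3SiOTf, 2,2'-bipyridyl, CH2Cl2, 0 °C) should give (2S)-2-[2,4-bis(triethylsilyloxy)-3-prenylphenyl]-5,7-bis(triethylsilyloxy)-6,8-diprenylchroman-4-one F4. Mild desilylation (KHF2, MeOH, 25 °C) comes back to the route at 25.

**Further compounds**
F1 | step 13 | (3S)-3-[2,4-bis(MOM-oxy)-3-prenylphenyl]-3-[3,5-bis(MOM-oxy)-2,4-diprenylphenoxy]propanoic acid | COCOc1cc(O[C@@H](CC(=O)O)c2ccc(OCOC)c(CC=C(C)C)c2OCOC)c(CC=C(C)C)c(OCOC)c1CC=C(C)C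
F2 | step 10 | ethyl 2-[2,4-bis(MOM-oxy)-3-prenylphenyl]-2-(tosylhydrazinylidene)acetate | CCOC(=O)C(=NNS(=O)(=O)c1ccc(C)cc1)c1ccc(OCOC)c(CC=C(C)C)c1OCOC
F3 | step 10 | ethyl 2-[2,4-bis(MOM-oxy)-3-prenylphenyl]-2-diazoacetate | CCOC(=O)C(=[N+]=[N-])c1ccc(OCOC)c(CC=C(C)C)c1OCOC
F4 | step 14 | (2S)-2-[2,4-bis(triethylsilyloxy)-3-prenylphenyl]-5,7-bis(triethylsilyloxy)-6,8-diprenylchroman-4-one | CC(C)=CCc1c(O[Si](CC)(CC)CC)ccc([C@@H]2CC(=O)c3c(O[Si](CC)(CC)CC)c(CC=C(C)C)c(O[Si](CC)(CC)CC)c(CC=C(C)C)c3O2)c1O[Si](CC)(CC)CC
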